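The route rests on disconnecting the lactone C6–O bond (and with it O–C12) in the last step. The C6 methylene of the ten-membered carbocycle (C1–C10) lies γ to the C12 carboxyl of the C11=C13 acrylic acid on C7. One enzymatic C6–H hydroxylation therefore creates the C6 stereocentre and, by spontaneous closure of the five-membered ring C6–O–C12–C11–C7, the lactone, which is the target itself. The precursor is the 6-deoxy seco acid that already carries the C8 isobutyrate, the ring-cis C1=C10 methyl enoate and the free C15 alcohol. It is assembled by an auxiliary-controlled Michael addition (C4), Morita–Baylis–Hillman and Wittig chain extensions and a chromium-mediated Barbier closure of C7–C8.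

Key step: step 15

Remark (numbering): ring carbons are C1–C10 with C1=C10; C11 (α-carbon), C12 (carboxyl) and C13 (methylene) form the acrylate on C7; C14 is the ester carbon on C10 and C15 the hydroxymethyl carbon on C4. The C1=C10 bond is cis within the ring (C2 and C9 on the same side) although its CIP descriptor is E.

Remark (precursor design): a free C8 hydroxyl is also γ to C12 and cis to the C7 side chain, so it would compete for lactonisation (8,12-olide) when the acid is unmasked and would later need selective acylation beside O15. The C8 isobutyrate is therefore installed before the acid is liberated, C12 is carried as a tert-butyl ester that resists the C8 alkoxide, the hydroxylation substrate is the 8-O-isobutyryl 6-deoxy seco acid 21, and its product is the target.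

Assumption: a costunolide-synthase-type P450 variant that accepts 21 is obtained by homologue screening or directed evolution.

Step 1
Reactants: 1 (4R)-4-benzyl-1,3-oxazolidin-2-one; 2 hex-5-enoic acid
Product: 3 (4R)-4-benzyl-3-(hex-5-enoyl)-1,3-oxazolidin-2-one
Conditions: 2, PivCl, Et3N, THF, −20 °C; then 1, LiCl, −20 °C → rt
Reagents that add atoms: none
Why: N-acylation of the oxazolidinone through the mixed pivalic anhydride (standard loading of an Evans auxiliary); no stereocentre is formed.

Step 2
Reactants: 3 (4R)-4-benzyl-3-(hex-5-enoyl)-1,3-oxazolidin-2-one; 4 tert-butyl acrylate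
Product: 5 tert-butyl (4S)-4-{[(4R)-4-benzyl-2-oxo-1,3-oxazolidin-3-yl]carbonyl}oct-7-enoate
Conditions: TiCl3(OiPr) (from TiCl4 and Ti(OiPr)4, 3:1), iPr2NEt, CH2Cl2, 0 °C; then 4, 0 °C
Reagents that add atoms: none
Why: Evans titanium-enolate Michael addition: the chelated Z-enolate adds to the acrylate on the face away from the benzyl group of the (R)-auxiliary (same facial sense as Evans alkylation), which sets C4.

Step 3
Reactants: 5 tert-butyl (4S)-4-{[(4R)-4-benzyl-2-oxo-1,3-oxazolidin-3-yl]carbonyl}oct-7-enoate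
Product: 6 tert-butyl (4S)-4-(hydroxymethyl)oct-7-enoate
Conditions: LiBH4, MeOH (1 equiv), Et2O, 0 °C
Reagents that add atoms: none
Why: Reductive removal of the auxiliary: LiBH4 reduces the activated exocyclic imide carbonyl much faster than the hindered tert-butyl ester, so C15 is released as the primary alcohol and C4 is untouched.

Step 4
Reactants: 6 tert-butyl (4S)-4-(hydroxymethyl)oct-7-enoate
Product: 7 tert-butyl (4S)-4-({[tert-butyl(dimethyl)silyl]oxy}methyl)oct-7-enoate
Conditions: TBSCl, imidazole, DMF, 0 °C → rt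
Reagents that add atoms: tert-butyldimethylsilyl chloride, CC(C)(C)[Si](C)(C)Cl
Why: Imidazole-promoted silylation protects O15 through the oxidative and organometallic steps and prevents lactol formation with the later C7 aldehyde; the ether is removed together with the tert-butyl ester in step 14.

Step 5
Reactants: 7 tert-butyl (4S)-4-({[tert-butyl(dimethyl)silyl]oxy}methyl)oct-7-enoate
Product: 8 (4S)-4-({[tert-butyl(dimethyl)silyl]oxy}methyl)oct-7-enal
Conditions: iBu2AlH (DIBAL, 1.1 equiv), CH2Cl2, −78 °C; MeOH, then aq. potassium sodium tartrate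
Reagents that add atoms: none
Why: Partial reduction of the ester: at −78 °C the aluminium hemiacetal formed from the tert-butyl ester persists and gives the C7 aldehyde only on work-up; the silyl ether and the alkene are inert.

Step 6
Reactants: 8 (4S)-4-({[tert-butyl(dimethyl)silyl]oxy}methyl)oct-7-enal; 4 tert-butyl acrylate
Product: 9 tert-butyl (6S)-6-({[tert-butyl(dimethyl)silyl]oxy}methyl)-3-hydroxy-2-methylidenedec-9-enoate (both C3 epimers)
Conditions: 4 (3 equiv), quinuclidine (0.5 equiv), MeOH (0.75 equiv), neat, rt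
Reagents that add atoms: none
Why: Morita–Baylis–Hillman reaction: quinuclidine adds to the acrylate and the resulting enolate adds to the aldehyde, methanol speeding the proton transfer; the carbinol (C7) forms as both epimers, which does not matter because this centre becomes sp2 in step 11.

Step 7
Reactants: 9 tert-butyl (6S)-6-({[tert-butyl(dimethyl)silyl]oxy}methyl)-3-hydroxy-2-methylidenedec-9-enoate
Product: 10 tert-butyl (6R)-6-({[tert-butyl(dimethyl)silyl]oxy}methyl)-3-hydroxy-2-methylidene-9-oxononanoate (both C3 epimers)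
Conditions: O3, CH2Cl2, −78 °C, stopped when 9 is consumed (TLC); then Me2S, −78 °C → rt
Reagents that add atoms: ozone, [O-][O+]=O
Why: Chemoselective ozonolysis: the isolated monosubstituted alkene reacts with electrophilic ozone far faster than the ester-conjugated 1,1-disubstituted alkene, and Me2S reduces the ozonide to the C1 aldehyde.

Step 8
Reactants: 11 methyl (triphenyl-λ5-phosphanylidene)acetate (2 equiv); 12 allyl bromide
Product: 14 methyl 2-(triphenyl-λ5-phosphanylidene)pent-4-enoate, via phosphonium bromide 13 (not isolated)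
Conditions: EtOAc, reflux; filtration of the precipitated phosphonium salt of 11
Reagents that add atoms: none
Why: C-Alkylation of the stabilised ylide by allyl bromide followed by transylidation (Bestmann procedure), the second equivalent of 11 acting as the base.

Step 9
Reactants: 10 tert-butyl (6R)-6-({[tert-butyl(dimethyl)silyl]oxy}methyl)-3-hydroxy-2-methylidene-9-oxononanoate; 14 methyl 2-(triphenyl-λ5-phosphanylidene)pent-4-enoate
Product: 15 1-tert-butyl 11-methyl (6S,9E)-6-({[tert-butyl(dimethyl)silyl]oxy}methyl)-3-hydroxy-2-methylidene-10-(prop-2-en-1-yl)undec-9-enedioate (both C3 epimers)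
Conditions: toluene, 80 °C
Reagents that add atoms: none
Why: Wittig olefination with an α-substituted stabilised ylide, which reacts only with the aldehyde and is E-selective as usual for stabilised ylides (C2 trans to the ester, hence cis to C9, the geometry the ring needs).

Step 10
Reactants: 15 1-tert-butyl 11-methyl (6S,9E)-6-({[tert-butyl(dimethyl)silyl]oxy}methyl)-3-hydroxy-2-methylidene-10-(prop-2-en-1-yl)undec-9-enedioate
Product: 16 1-tert-butyl 11-methyl (6S,9E)-6-({[tert-butyl(dimethyl)silyl]oxy}methyl)-3-hydroxy-2-methylidene-10-(2-oxoethyl)undec-9-enedioate (both C3 epimers)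
Conditions: O3, CH2Cl2, −78 °C, stopped when 15 is consumed (TLC); then Me2S, −78 °C → rt
Reagents that add atoms: ozone, [O-][O+]=O
Why: Second chemoselective ozonolysis: only the terminal vinyl group is electron-rich enough to react at −78 °C, the trisubstituted enoate and the acrylate being deactivated by their ester groups; this unmasks the C8 aldehyde.

Step 11
Reactants: 16 1-tert-butyl 11-methyl (6S,9E)-6-({[tert-butyl(dimethyl)silyl]oxy}methyl)-3-hydroxy-2-methylidene-10-(2-oxoethyl)undec-9-enedioate
Product: 17 1-tert-butyl 11-methyl (2Z,6S,9E)-2-(bromomethyl)-6-({[tert-butyl(dimethyl)silyl]oxy}methyl)-10-(2-oxoethyl)undeca-2,9-dienedioate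
Conditions: NBS, Me2S (premixed), CH2Cl2, −20 → 0 °C
Reagents that add atoms: N-bromosuccinimide, O=C1CCC(=O)N1Br
Why: Corey–Kim-type activation of the allylic alcohol by the NBS·Me2S complex and SN2′ displacement by bromide give the (Z)-2-(bromomethyl)enoate (C6 cis to CH2Br) with allylic transposition; the aldehyde and the silyl ether do not react.

Step 12
Reactants: 17 1-tert-butyl 11-methyl (2Z,6S,9E)-2-(bromomethyl)-6-({[tert-butyl(dimethyl)silyl]oxy}methyl)-10-(2-oxoethyl)undeca-2,9-dienedioate
Product: 18 methyl (1E,5S,8R,9R)-8-[3-(tert-butoxy)-3-oxoprop-1-en-2-yl]-5-({[tert-butyl(dimethyl)silyl]oxy}methyl)-9-hydroxycyclodec-1-ene-1-carboxylate (route numbering 4S,7R,8R; 7-H and 8-H cis)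
Conditions: CrCl2 (8 equiv), degassed THF, rt, syringe-pump addition of 17 (final 2 mM); aq. NH4Cl
Reagents that add atoms: none
Why: Intramolecular Nozaki–Hiyama (Barbier-type) allylation: divalent chromium inserts into the allylic C–Br bond and the (Z)-γ-substituted allylchromium adds to the C8 aldehyde through a chair Zimmerman–Traxler transition state with C9 equatorial, which gives the syn adduct (7-H and 8-H cis) and the exocyclic C11=C13 acrylate, while the ring-cis enoate and high dilution favour ten-membered ring closure; the face relative to C4 rests on the pseudo-equatorial preference of the C4 CH2OTBS group in the forming ring and is the least certain element of this step.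

Step 13
Reactants: 18 methyl (1E,5S,8R,9R)-8-[3-(tert-butoxy)-3-oxoprop-1-en-2-yl]-5-({[tert-butyl(dimethyl)silyl]oxy}methyl)-9-hydroxycyclodec-1-ene-1-carboxylate; 19 2-methylpropanoic anhydride
Product: 20 methyl (1E,5S,8R,9R)-8-[3-(tert-butoxy)-3-oxoprop-1-en-2-yl]-5-({[tert-butyl(dimethyl)silyl]oxy}methyl)-9-[(2-methylpropanoyl)oxy]cyclodec-1-ene-1-carboxylate
Conditions: 19, DMAP (0.2 equiv), Et3N, CH2Cl2, 0 °C → rt
Reagents that add atoms: none
Why: DMAP-catalysed acylation of the secondary alcohol (nucleophilic catalysis through the N-acylpyridinium ion) installs the isobutyrate of the target with retention at C8 and blocks O8 from lactonising onto C12.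

Step 14
Reactants: 20 methyl (1E,5S,8R,9R)-8-[3-(tert-butoxy)-3-oxoprop-1-en-2-yl]-5-({[tert-butyl(dimethyl)silyl]oxy}methyl)-9-[(2-methylpropanoyl)oxy]cyclodec-1-ene-1-carboxylate
Product: 21 methyl (1E,5S,8R,9R)-8-(1-carboxyethenyl)-5-(hydroxymethyl)-9-[(2-methylpropanoyl)oxy]cyclodec-1-ene-1-carboxylate (8-O-isobutyryl 6-deoxy seco acid; route numbering 4S,7R,8R)
Conditions: TFA–CH2Cl2–H2O (10:10:1), 0 °C → rt
Reagents that add atoms: none
Why: Acidolysis: the tert-butyl ester is cleaved through the tert-butyl cation (loss of 2-methylpropene) and the primary silyl ether is hydrolysed, whereas the methyl ester and the secondary isobutyrate are stable to aqueous trifluoroacetic acid; no stereocentre is affected.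

Step 15
Reactants: 21 methyl (1E,5S,8R,9R)-8-(1-carboxyethenyl)-5-(hydroxymethyl)-9-[(2-methylpropanoyl)oxy]cyclodec-1-ene-1-carboxylate
Product: 23 methyl (3aS,4R,6E,10S,11aR)-10-(hydroxymethyl)-3-methylidene-4-[(2-methylpropanoyl)oxy]-2-oxo-2,3,3a,4,5,8,9,10,11,11a-decahydrocyclodeca[b]furan-6-carboxylate (target; route numbering 4S,6R,7S,8R), via 6α-hydroxy seco acid 22 (not isolated)
Conditions: yeast microsomes containing an evolved costunolide-synthase-type cytochrome P450 (CYP71BL family) and its NADPH–cytochrome P450 reductase, NADPH (cat.), phosphite dehydrogenase, Na2HPO3, air, KH2PO4/K2HPO4 buffer pH 7.5, 30 °C; then pH 5, rt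
Reagents that add atoms: dioxygen, O=O
Why: Proposed new method: the P450 haem, as its formally tetravalent iron-oxo porphyrin radical cation, abstracts the α-hydrogen of the C6 methylene and returns hydroxyl to the same face by oxygen rebound, and the 6α-alcohol 22, being γ to the C12 carboxyl, closes the lactone by acyl substitution at C12 with loss of water, in the active site or on brief acidification. The closest known reaction type is the 6α-hydroxylation and lactonisation of germacrene acids by costunolide-synthase-class P450s, which also accept 8β-oxygenated acids; a 4,5-saturated, 1(10)-cis ring with a C14 ester and an 8-O-acyl group has not been shown as a substrate, so homologue screening or directed evolution is presupposed. The ring C6–O–C12–C11–C7 closes in the 5-exo-trig mode and becomes trans-fused. The new C6 stereocentre is controlled by the enzyme pocket, which exposes only the α-hydrogen of C6 to the oxidant, and rebound occurs with retention, so O6 ends trans to the C7 acrylate. The step needs selectivity for the unactivated C6–H over the allylic C2–H and C9–H, the tertiary allylic C7–H and both alkenes; the anchored C12 carboxylate holds the γ-methylene C6 over the iron, the two alkenes are electron-poor and so resist epoxidation, and C8–H is deactivated by its acyloxy group. Because O8 is already esterified, only O6 can lactonise onto C12.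

Compound list
1 | (4R)-4-benzyl-1,3-oxazolidin-2-one | O=C1N[C@H](Cc2ccccc2)CO1 | starting material
2 | hex-5-enoic acid | C=CCCCC(=O)O | starting material
3 | (4R)-4-benzyl-3-(hex-5-enoyl)-1,3-oxazolidin-2-one | C=CCCCC(=O)N1[C@H](Cc2ccccc2)COC1=O | intermediate
4 | tert-butyl acrylate | C=CC(=O)OC(C)(C)C | starting material
5 | tert-butyl (4S)-4-{[(4R)-4-benzyl-2-oxo-1,3-oxazolidin-3-yl]carbonyl}oct-7-enoate | C=CCC[C@@H](CCC(=O)OC(C)(C)C)C(=O)N1[C@H](Cc2ccccc2)COC1=O | intermediate
6 | tert-butyl (4S)-4-(hydroxymethyl)oct-7-enoate | C=CCC[C@@H](CCC(=O)OC(C)(C)C)CO | intermediate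
7 | tert-butyl (4S)-4-({[tert-butyl(dimethyl)silyl]oxy}methyl)oct-7-enoate | C=CCC[C@@H](CCC(=O)OC(C)(C)C)CO[Si](C)(C)C(C)(C)C | intermediate
8 | (4S)-4-({[tert-butyl(dimethyl)silyl]oxy}methyl)oct-7-enal | C=CCC[C@@H](CCC=O)CO[Si](C)(C)C(C)(C)C | intermediate
9 | tert-butyl (6S)-6-({[tert-butyl(dimethyl)silyl]oxy}methyl)-3-hydroxy-2-methylidenedec-9-enoate (both C3 epimers) | C=CCC[C@@H](CCC(O)C(=C)C(=O)OC(C)(C)C)CO[Si](C)(C)C(C)(C)C | intermediate
10 | tert-butyl (6R)-6-({[tert-butyl(dimethyl)silyl]oxy}methyl)-3-hydroxy-2-methylidene-9-oxononanoate (both C3 epimers) | O=CCC[C@@H](CCC(O)C(=C)C(=O)OC(C)(C)C)CO[Si](C)(C)C(C)(C)C | intermediate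
11 | methyl (triphenyl-λ5-phosphanylidene)acetate | COC(=O)C=P(c1ccccc1)(c1ccccc1)c1ccccc1 | starting material
12 | allyl bromide | C=CCBr | starting material
13 | (1-methoxy-1-oxopent-4-en-2-yl)triphenylphosphonium bromide | C=CCC(C(=O)OC)[P+](c1ccccc1)(c1ccccc1)c1ccccc1.[Br-] | intermediate (not isolated)
14 | methyl 2-(triphenyl-λ5-phosphanylidene)pent-4-enoate | C=CCC(C(=O)OC)=P(c1ccccc1)(c1ccccc1)c1ccccc1 | intermediate
15 | 1-tert-butyl 11-methyl (6S,9E)-6-({[tert-butyl(dimethyl)silyl]oxy}methyl)-3-hydroxy-2-methylidene-10-(prop-2-en-1-yl)undec-9-enedioate (both C3 epimers) | C=CC/C(C(=O)OC)=C\CC[C@@H](CCC(O)C(=C)C(=O)OC(C)(C)C)CO[Si](C)(C)C(C)(C)C | intermediate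
16 | 1-tert-butyl 11-methyl (6S,9E)-6-({[tert-butyl(dimethyl)silyl]oxy}methyl)-3-hydroxy-2-methylidene-10-(2-oxoethyl)undec-9-enedioate (both C3 epimers) | O=CC/C(C(=O)OC)=C\CC[C@@H](CCC(O)C(=C)C(=O)OC(C)(C)C)CO[Si](C)(C)C(C)(C)C | intermediate
17 | 1-tert-butyl 11-methyl (2Z,6S,9E)-2-(bromomethyl)-6-({[tert-butyl(dimethyl)silyl]oxy}methyl)-10-(2-oxoethyl)undeca-2,9-dienedioate | O=CC/C(C(=O)OC)=C\CC[C@@H](CC/C=C(\CBr)C(=O)OC(C)(C)C)CO[Si](C)(C)C(C)(C)C | intermediate
18 | methyl (1E,5S,8R,9R)-8-[3-(tert-butoxy)-3-oxoprop-1-en-2-yl]-5-({[tert-butyl(dimethyl)silyl]oxy}methyl)-9-hydroxycyclodec-1-ene-1-carboxylate | C=C(C(=O)OC(C)(C)C)[C@H]1CC[C@@H](CO[Si](C)(C)C(C)(C)C)CC/C=C(/C(=O)OC)C[C@H]1O | intermediate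
19 | 2-methylpropanoic anhydride | CC(C)C(=O)OC(=O)C(C)C | starting material
20 | methyl (1E,5S,8R,9R)-8-[3-(tert-butoxy)-3-oxoprop-1-en-2-yl]-5-({[tert-butyl(dimethyl)silyl]oxy}methyl)-9-[(2-methylpropanoyl)oxy]cyclodec-1-ene-1-carboxylate | C=C(C(=O)OC(C)(C)C)[C@H]1CC[C@@H](CO[Si](C)(C)C(C)(C)C)CC/C=C(/C(=O)OC)C[C@H]1OC(=O)C(C)C | intermediate
21 | methyl (1E,5S,8R,9R)-8-(1-carboxyethenyl)-5-(hydroxymethyl)-9-[(2-methylpropanoyl)oxy]cyclodec-1-ene-1-carboxylate (8-O-isobutyryl 6-deoxy seco acid) | C=C(C(=O)O)[C@H]1CC[C@@H](CO)CC/C=C(/C(=O)OC)C[C@H]1OC(=O)C(C)C | intermediate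
22 | methyl (1E,5S,7R,8S,9R)-8-(1-carboxyethenyl)-7-hydroxy-5-(hydroxymethyl)-9-[(2-methylpropanoyl)oxy]cyclodec-1-ene-1-carboxylate (6α-hydroxy seco acid) | C=C(C(=O)O)[C@H]1[C@H](O)C[C@@H](CO)CC/C=C(/C(=O)OC)C[C@H]1OC(=O)C(C)C | intermediate (not isolated)
23 | methyl (3aS,4R,6E,10S,11aR)-10-(hydroxymethyl)-3-methylidene-4-[(2-methylpropanoyl)oxy]-2-oxo-2,3,3a,4,5,8,9,10,11,11a-decahydrocyclodeca[b]furan-6-carboxylate | C=C1C(=O)O[C@@H]2C[C@@H](CO)CC/C=C(/C(=O)OC)C[C@@H](OC(=O)C(C)C)[C@@H]12 | target

Total step count: 15. Longest linear sequence: 14 (steps 1–7 and 9–15; step 8 prepares the ylide).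

Steps most likely to fail

1. Step 15. The process at risk is lack of turnover of the unnatural acid, or oxygen delivery to the allylic C2 or C9 methylenes instead of C6. The fallback uses known chemistry and installs the C6 oxygen before the ring is built; it sets out from aldehyde 8 and comes back at hydroxy acid 22. L-Proline-catalysed α-aminoxylation of 8 with nitrosobenzene, followed by NaBH4 in the same flask, should give anilinooxy alcohol F1, with the oxygen delivered under catalyst control to the face that becomes 6α (2R in F1). CuSO4-catalysed N–O cleavage in MeOH gives diol F2, and Et3SiCl/imidazole gives bis(triethylsilyl) ether F3. Swern oxidation ((COCl)2, DMSO, Et3N), which attacks only the primary triethylsilyl ether, gives α-silyloxy aldehyde F4. Base-free vinylalumination (tert-butyl propiolate, iBu2AlH, N-methylmorpholine N-oxide, THF), chosen so that C6 is not epimerised, gives hydroxy acrylate F5. Ozonolysis as in step 7 gives aldehyde F6, Wittig reaction with 14 as in step 9 gives enoate F7, ozonolysis as in step 10 gives aldehyde F8, and NBS/Me2S as in step 11 gives bromo aldehyde F9. CrCl2 closure as in step 12 gives ring alcohol F10, where the adjacent C6 silyloxy centre adds 1,2-induction, and acylation with 19 gives isobutyrate F11. TFA–CH2Cl2–H2O then removes the tert-butyl ester and both silyl ethers to give 22, which lactonises under these acidic conditions to 23.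

2. Step 12. The process at risk is erosion of the chair (syn) selectivity by the ten-membered tether, so that addition through a boat-like arrangement gives the C8 epimer; competing intermolecular coupling is limited by dilution. The fallback accepts the epimer and corrects it by invertive esterification; it sets out from 17 and comes back at 20. The same CrCl2 closure would then give the 8-epimeric ring alcohol F12, and a Mitsunobu reaction with 2-methylpropanoic acid (PPh3, DIAD, toluene, 0 °C → rt) converts F12 with inversion at C8 directly into isobutyrate 20, so step 13 is skipped.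

3. Step 11. The process at risk is enolisation of the β,γ-unsaturated aldehyde 16 and migration of the C1=C10 double bond into conjugation with C8 (to C9=C10) during bromination and chromatography. The fallback reverses the order so that the aldehyde is formed last and never purified; it sets out from 15 and comes back at 17. NBS/Me2S on 15 gives allylic bromide F13, which still carries the terminal vinyl group. Dihydroxylation–periodate cleavage of that vinyl group (OsO4 cat., NaIO4, 2,6-lutidine, dioxane–H2O, rt) then gives 17, which is used crude in step 12.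

Further compounds
F1 | step 15 | (2R,4S)-2-(anilinooxy)-4-({[tert-butyl(dimethyl)silyl]oxy}methyl)oct-7-en-1-ol | C=CCC[C@@H](C[C@@H](ONc1ccccc1)CO)CO[Si](C)(C)C(C)(C)C
F2 | step 15 | (2R,4S)-4-({[tert-butyl(dimethyl)silyl]oxy}methyl)oct-7-ene-1,2-diol | C=CCC[C@@H](C[C@@H](O)CO)CO[Si](C)(C)C(C)(C)C
F3 | step 15 | 1,2-bis(triethylsilyl) ether of F2 | C=CCC[C@@H](C[C@@H](O[Si](CC)(CC)CC)CO[Si](CC)(CC)CC)CO[Si](C)(C)C(C)(C)C
F4 | step 15 | (2R,4S)-4-({[tert-butyl(dimethyl)silyl]oxy}methyl)-2-[(triethylsilyl)oxy]oct-7-enal | C=CCC[C@@H](C[C@@H](O[Si](CC)(CC)CC)C=O)CO[Si](C)(C)C(C)(C)C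
F5 | step 15 | 4-(triethylsilyloxy) analogue of 9 (route C6 oxygenated; both C3 epimers) | C=CCC[C@@H](C[C@@H](O[Si](CC)(CC)CC)C(O)C(=C)C(=O)OC(C)(C)C)CO[Si](C)(C)C(C)(C)C
F6 | step 15 | 4-(triethylsilyloxy) analogue of 10 | O=CCC[C@@H](C[C@@H](O[Si](CC)(CC)CC)C(O)C(=C)C(=O)OC(C)(C)C)CO[Si](C)(C)C(C)(C)C
F7 | step 15 | 4-(triethylsilyloxy) analogue of 15 | C=CC/C(C(=O)OC)=C\CC[C@@H](C[C@@H](O[Si](CC)(CC)CC)C(O)C(=C)C(=O)OC(C)(C)C)CO[Si](C)(C)C(C)(C)C
F8 | step 15 | 4-(triethylsilyloxy) analogue of 16 | O=CC/C(C(=O)OC)=C\CC[C@@H](C[C@@H](O[Si](CC)(CC)CC)C(O)C(=C)C(=O)OC(C)(C)C)CO[Si](C)(C)C(C)(C)C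
F9 | step 15 | 4-(triethylsilyloxy) analogue of 17 (2Z,9E) | O=CC/C(C(=O)OC)=C\CC[C@@H](C[C@@H](O[Si](CC)(CC)CC)/C=C(\CBr)C(=O)OC(C)(C)C)CO[Si](C)(C)C(C)(C)C
F10 | step 15 | 7-(triethylsilyloxy) analogue of 18 (route C6 oxygen trans to the C7 acrylate) | C=C(C(=O)OC(C)(C)C)[C@H]1[C@H](O[Si](CC)(CC)CC)C[C@@H](CO[Si](C)(C)C(C)(C)C)CC/C=C(/C(=O)OC)C[C@H]1O
F11 | step 15 | 7-(triethylsilyloxy) analogue of 20 | C=C(C(=O)OC(C)(C)C)[C@H]1[C@H](O[Si](CC)(CC)CC)C[C@@H](CO[Si](C)(C)C(C)(C)C)CC/C=C(/C(=O)OC)C[C@H]1OC(=O)C(C)C
F12 | step 12 | 9-epimer of 18 (route C8 epimer; 7-H and 8-H trans) | C=C(C(=O)OC(C)(C)C)[C@H]1CC[C@@H](CO[Si](C)(C)C(C)(C)C)CC/C=C(/C(=O)OC)C[C@@H]1O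
F13 | step 11 | 1-tert-butyl 11-methyl (2Z,6S,9E)-2-(bromomethyl)-6-({[tert-butyl(dimethyl)silyl]oxy}methyl)-10-(prop-2-en-1-yl)undeca-2,9-dienedioate | C=CC/C(C(=O)OC)=C\CC[C@@H](CC/C=C(\CBr)C(=O)OC(C)(C)C)CO[Si](C)(C)C(C)(C)C
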